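The ratio I started from was protic impurity to starting complex, 0.500 in the east run. I supposed that each impurity destroys one incoming ligand for good.

| flask | starting complex | incoming ligand | leaving ligand | protic impurity | remark | time |
|---|---|---|---|---|---|---|
| east | 0.13 M | 0.63 equiv | 1 equiv | 0.065 M | run made earlier |  |
| south-east | 0.13 M | 3.7 equiv | 1 equiv | 0.065 M | run made earlier |  |
| Tuesday's | 0.13 M | 0.500 equiv | 1.00 equiv | 0.0650 M |  | 5.0 d |
| Sunday's | 0.13 M | 2.50 equiv | 1.00 equiv | 0.0650 M |  | 5.0 d |
| Monday's | 0.13 M | 3.00 equiv | 1.00 equiv | 0.0650 M |  | 5.0 d |

| run | time / d | complex with one exchanged / % |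
|---|---|---|
| east | 0.250 | 18.5 |
| east | 0.833 | 21.8 |
| east | 1.25 | 21.4 |
| east | 2.00 | 21.4 |
| east | 3.00 | 20.8 |
| east | 4.00 | 19.8 |
| east | 5.00 | 19.0 |
| south-east | 0.625 | 72.7 |
| south-east | 1.25 | 75.2 |
| south-east | 2.00 | 73.8 |
| south-east | 3.00 | 73.5 |
| south-east | 4.00 | 74.0 |
| south-east | 5.00 | 74.4 |

(standard deviation of a reading: 0.5 percentage points)

* final complex with one exchanged, as a percentage of the starting complex charged, for each flask in turn (Tuesday's, Sunday's, Monday's)

- the numbers in the tables scatter by 0.5 percentage points (one standard deviation)
- a reading or a percentage of complex with one exchanged counts all its forms, free or not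

On that supposition the east run keeps 0.130 equiv. This is the net charge: equivalents of incoming ligand charged minus equivalents of protic impurity charged, per starting complex. The east run's net charge is positive, so I took the impurity as the limiting reagent of that quench in the east run.

My first estimate was that the east run would read the net charge as a percentage. But its highest reading was 21.8%, more than 13.0%, and its reading at 5.00 d was 19.0%. So I read the net charge as where the reading was heading, not as its value at that time.

Tuesday's has a net charge of 0 equiv, yet I did not expect zero at the asked time. Scaling the highest east reading by the charge gave 17.3%, and subtracting the fall of 2.8 percentage points between those east readings left my estimate of 14.5% for Tuesday's.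

More net charge ought to give more product, which would put Sunday's and Monday's below south-east's 74.0%. The objection is that south-east, at 3.20 equiv, has ample ligand and still stays flat there. I assigned the remaining 26.0% to complex with two exchanged. That reading gives Q = c(complex with two exchanged) c(leaving ligand) / (c(complex with one exchanged) c(incoming ligand)) = 0.409.

Holding Q and using net charges of 2.00 and 2.50 equiv, I reckoned 85.9% for Sunday's and 80.4% for Monday's, Sunday's being higher. This reckoning of mine sets leftover starting complex to zero, and that is an assumption, because no reading of starting complex stands in the two runs.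

The forecast, assuming that the impurity “ties up incoming ligand”, gave 15%, 62% and 67.7%. Its Sunday's value is lower than mine, and it rises from Sunday's to Monday's where mine falls.

The flasks gave 13.2% for Tuesday's, 85.5% for Sunday's and 80.8% for Monday's.

    starting complex + incoming ligand ⇌ leaving ligand + complex with one exchanged (K = 43.0, k = 1.10 M⁻¹ h⁻¹)
    complex with one exchanged + incoming ligand ⇌ leaving ligand + complex with two exchanged (K = 0.660, k = 0.500 M⁻¹ h⁻¹)
    crystals ⇌ complex with one exchanged, rate k3*(cs3 - [complex with one exchanged]) while solid is left; crystals form when [complex with one exchanged] > cs3 (solubility = 0.0560 M, k = 12.0 h⁻¹)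
    protic impurity + incoming ligand → quenched reagent (k = 6.60 M⁻¹ h⁻¹)

Sunday's figure includes 42.4% as crystals, beside 12.2% of complex with two exchanged. Sunday's net charge of 2.00 equiv can be found in that flask at 5.00 d: the uptake of 1.10 equiv plus 0.901 equiv of unbound incoming ligand makes 2.00 equiv.

The earlier runs and the new flask come from a simulation on assumed constants, and the scatter is random.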